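**Retrosynthetic overview**
- Numbering: seven-membered ring C1(OAc)–C2–C3(Me)–C7(H)–C8(OAr)–C9=C10(Me); five-membered ring C3–C4–C5–C6(OH, iPr)–C7. The strategy rests on the C1 oxygen and the C6 carbinol carbon being 1,5-related along C1–C2–C3–C7–C6, with C3 quaternary. Reconnecting C1–C7 turns this into an aldol unit C1(O)–C7–C6(=O) held in a cyclobutane C1–C2–C3–C7.
- Late stage: the C1 acetate comes from a C1 enone (1,2-reduction, then inversion with acetic acid), the C9=C10 bond from dehydrogenation of the C1 ketone, the aroate from the C8 alcohol, and the isopropyl carbinol from the C6 ketone of a hydroazulene-1,6-dione.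
- Key disconnection: the 1,6-dione goes back to a cyclopentenyl enol acetate by retro-aldol cleavage of C1–C7 and [2+2] photocycloaddition (C7–C3 and C1–C2). Ring order: the cyclopentene C1/C7/C8/C9/C10 is bought, the five-membered ring C3–C7 closes first, the cyclobutane second, and the seven-membered ring appears last by fragmentation.
- The enol acetate comes from (R)-4-silyloxycyclopentenone (source of C8) by iodination/methylation (C10 methyl) and an α′-aldol with 4-methylpent-4-enal; this replaces any reduction of an enolised 2-acyl-1,3-dione, which would not be selective.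

Key step: step 7

Remark: C10 arises as an epimer mixture in step 4 and is drawn throughout as the epimer with methyl cis to the C8 oxygen (it becomes sp2 in step 12); 4-methylpent-4-enal is taken as a catalogue aldehyde.

**Step 1**
Reactants: 1 (R)-4-(tert-butyldimethylsilyloxy)cyclopent-2-en-1-one
Product: 2 (R)-4-(tert-butyldimethylsilyloxy)-2-iodocyclopent-2-en-1-one
Conditions: I2, pyridine/CH2Cl2 (1:1), 0 °C → rt
Reagents that add atoms: iodine, II
Why: α-Iodination of the enone by pyridine-mediated addition–elimination (Baylis–Hillman-type halogenation) is standard for 4-silyloxycyclopentenones and does not touch the stereocentre that becomes C8.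

**Step 2**
Reactants: 2 (R)-4-(tert-butyldimethylsilyloxy)-2-iodocyclopent-2-en-1-one
Product: 3 (R)-4-(tert-butyldimethylsilyloxy)-2-methylcyclopent-2-en-1-one
Conditions: Me4Sn, PdCl2(PhCN)2 (5 mol%), AsPh3, CuI, NMP, 80 °C
Reagents that add atoms: tetramethylstannane, C[Sn](C)(C)C
Why: Stille cross-coupling of the 2-iodoenone is neutral, so the base-sensitive β-silyloxy enone survives, and it places the future C10 methyl without creating a stereocentre.

**Step 3**
Reactants: 3 (R)-4-(tert-butyldimethylsilyloxy)-2-methylcyclopent-2-en-1-one; 4 4-methylpent-4-enal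
Product: 6 4-(tert-butyldimethylsilyloxy)-5-(1-hydroxy-4-methylpent-4-enyl)-2-methylcyclopent-2-en-1-one (4,5-trans; carbinol epimers), via lithium enolate 5 (not isolated)
Conditions: LiN(iPr)2 (LDA), THF, −78 °C; then 4, −78 °C; NH4Cl (aq) at −78 °C
Reagents that add atoms: none
Why: Kinetic α′-deprotonation gives the cross-conjugated enolate, which keeps its silyloxy group at −78 °C because its loss would give a cyclopentadienone, and the aldol addition occurs anti to the silyloxy group (4,5-trans); the carbinol centre is a mixture that step 5 erases.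

**Step 4**
Reactants: 6 4-(tert-butyldimethylsilyloxy)-5-(1-hydroxy-4-methylpent-4-enyl)-2-methylcyclopent-2-en-1-one
Product: 7 3-(tert-butyldimethylsilyloxy)-2-(1-hydroxy-4-methylpent-4-enyl)-5-methylcyclopentan-1-one (2,3-trans; C5 epimers)
Conditions: [(Ph3P)CuH]6 (0.4 equiv), H2O (3 equiv), benzene, rt
Reagents that add atoms: none
Why: Copper hydride conjugate reduction (Stryker reduction) takes the enone C=C and leaves the isolated 1,1-disubstituted alkene and the ketone; the methyl-bearing centre (C10) is set by protonation of the copper enolate without reliable control, which does not matter.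

**Step 5**
Reactants: 7 3-(tert-butyldimethylsilyloxy)-2-(1-hydroxy-4-methylpent-4-enyl)-5-methylcyclopentan-1-one
Product: 8 3-(tert-butyldimethylsilyloxy)-5-methyl-2-(4-methylpent-4-enoyl)cyclopentan-1-one (enolised β-diketone)
Conditions: Dess–Martin periodinane (1.2 equiv), NaHCO3, CH2Cl2, 0 °C → rt
Reagents that add atoms: none
Why: Dess–Martin oxidation of a β-hydroxy ketone gives the β-diketone under buffered, non-basic conditions, so the β-silyloxy group is not eliminated; C7 becomes sp2 in the enol.

**Step 6**
Reactants: 8 3-(tert-butyldimethylsilyloxy)-5-methyl-2-(4-methylpent-4-enoyl)cyclopentan-1-one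
Product: 9 (3S)-3-(tert-butyldimethylsilyloxy)-5-methyl-2-(4-methylpent-4-enoyl)cyclopent-1-en-1-yl acetate
Conditions: Ac2O, pyridine, DMAP (cat.), CH2Cl2, 0 °C
Reagents that add atoms: acetic anhydride, CC(=O)OC(C)=O
Why: O-Acylation of the enolised 2-acylcyclopentanone at the ring oxygen gives the endocyclic enol acetate (C1=C7), because the exocyclic enol ester would suffer allylic 1,3-strain with the C8 silyloxy group and DMAP-mediated acyl transfer lets the isomers equilibrate.

**Step 7**
Reactants: 9 (3S)-3-(tert-butyldimethylsilyloxy)-5-methyl-2-(4-methylpent-4-enoyl)cyclopent-1-en-1-yl acetate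
Product: 12 (3R,7S,8S)-8-(tert-butyldimethylsilyloxy)-3,10-dimethyl trans-fused hydroazulene-1,6-dione (skeleton numbering), via photoadduct acetate 10 (not isolated), via cyclobutanol 11 (not isolated)
Conditions: hν (medium-pressure Hg lamp, Pyrex filter, λ > 300 nm), degassed MeCN (0.01 M), 20 °C; then K2CO3, MeOH, 0 °C → rt, held until the C7 epimers have equilibrated
Reagents that add atoms: none
Why: Irradiation excites the β-acetoxy enone (C6=O conjugated with C7=C1) to its triplet, which adds stepwise to the tethered alkene: C7–C3 forms first by 1,5-closure (5-exo mode, the rule of five for a three-atom tether) and closes the cyclopentanone ring C3–C4–C5–C6–C7, and the 1,4-biradical then collapses through C1–C2 by biradical recombination to the fused ("straight") cyclobutane C1–C2–C3–C7. Carbonate in methanol transesterifies the tertiary acetate, and the C1 alkoxide cleaves C1–C7 by retro-aldol, driven by cyclobutane strain and the C6 carbonyl, so the four-membered ring and the original cyclopentane merge into the seven-membered ring (ring expansion by fragmentation, not by closure). The closest known reaction type is the intramolecular de Mayo reaction of enol esters of 2-acylcycloalkanones that carry the alkene in the acyl chain, followed by retro-aldol two-carbon ring expansion. C3 is set by the alkene adding to the face of C7 anti to the silyloxy group on the adjacent C8, which places the C3 methyl trans to the C8 oxygen on the seven-membered ring as in the target; the step needs this facial selectivity and the straight regiochemistry, and the bulky silyloxy group next to the reacting carbon and the three-atom tether secure them. C7 is set by protonation of the C6/C7 enolate and is expected to equilibrate in the same medium to the trans-fused epimer (H7 anti to the C3 methyl, C6 branch trans to the C8 silyloxy group); C10 may epimerise, which is immaterial.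

**Step 8**
Reactants: 12 (3R,7S,8S)-8-(tert-butyldimethylsilyloxy)-3,10-dimethyl trans-fused hydroazulene-1,6-dione
Product: 13 (3R,7S,8S)-8-hydroxy-3,10-dimethyl trans-fused hydroazulene-1,6-dione
Conditions: HF·pyridine, pyridine, THF, 0 °C → rt
Reagents that add atoms: none
Why: Desilylation with buffered HF·pyridine generates no enolate, so the β-hydroxy ketone should neither dehydrate nor undergo retro-aldol, and C7 keeps its configuration.

**Step 9**
Reactants: 13 (3R,7S,8S)-8-hydroxy-3,10-dimethyl trans-fused hydroazulene-1,6-dione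
Product: 14 (3R,6R,7S,8S)-6,8-dihydroxy-6-isopropyl-3,10-dimethyl trans-fused hydroazulen-1-one
Conditions: iPrMgCl (4 equiv), CeCl3 (anhydrous, 4 equiv), THF, −78 → −40 °C; NH4Cl (aq)
Reagents that add atoms: isopropylmagnesium chloride, CC(C)[Mg]Cl
Why: In this organocerium (Imamoto) addition the first equivalent forms the C8 alkoxide, which cannot be expelled and which holds the metal next to the C6 carbonyl in a six-membered chelate, activating this cyclopentanone over the unactivated seven-ring C1 ketone while cerium suppresses enolisation and β-hydride reduction; the isopropyl group enters the cyclopentanone face that carries only H7, anti to the angular methyl and to the C7–C8 bond, so the C6 hydroxyl ends cis to the methyl (6R).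

**Step 10**
Reactants: 15 4-hydroxybenzoic acid
Product: 17 4-(triisopropylsilyloxy)benzoic acid, via bis-silylated benzoate 16 (not isolated)
Conditions: TIPSCl (2.2 equiv), imidazole, DMF, rt; then K2CO3, THF/MeOH/H2O, rt; citric acid (aq)
Reagents that add atoms: chlorotriisopropylsilane, CC(C)[Si](Cl)(C(C)C)C(C)C
Why: Exhaustive silylation followed by selective hydrolysis of the labile silyl ester (protecting-group chemistry) leaves the aryl TIPS ether, which will survive borohydride and Mitsunobu conditions and come off with buffered fluoride.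

**Step 11**
Reactants: 14 (3R,6R,7S,8S)-6,8-dihydroxy-6-isopropyl-3,10-dimethyl trans-fused hydroazulen-1-one; 17 4-(triisopropylsilyloxy)benzoic acid
Product: 18 C8 4-(triisopropylsilyloxy)benzoate of 14 (C1 ketone; C6 hydroxyl free)
Conditions: DCC, DMAP, CH2Cl2, rt → 40 °C
Reagents that add atoms: none
Why: Steglich esterification acylates the secondary C8 hydroxyl while the tertiary C6 hydroxyl is inert, and C8 keeps its configuration because its C–O bond is not broken.

**Step 12**
Reactants: 18 C8 4-(triisopropylsilyloxy)benzoate of 14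
Product: 19 (3R,6R,7S,8S)-C9=C10 enone (10-methyl-hydroazulen-9-en-1-one bearing the C8 aroate and the C6 carbinol)
Conditions: IBX (2.5 equiv), DMSO/PhF (1:2), 70 °C
Reagents that add atoms: none
Why: IBX dehydrogenation of the ketone through its enol can only give an enone on the C10 side because C3 is quaternary, so the C9=C10 bond forms regiospecifically and the C10 centre is removed; the tertiary alcohol, the ester and the aryl silyl ether tolerate IBX.

**Step 13**
Reactants: 19 (3R,6R,7S,8S)-C9=C10 enone
Product: 20 (1R,3R,6R,7S,8S)-allylic alcohol (C1 hydroxyl cis to the C3 methyl)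
Conditions: NaBH4, CeCl3·7H2O, MeOH/THF, −40 °C
Reagents that add atoms: none
Why: Luche reduction gives clean 1,2-reduction of the enone, and hydride is expected to enter C1 from the face anti to the axial angular methyl on C3 (1,3-related), which gives the (1R) alcohol.

**Step 14**
Reactants: 20 (1R,3R,6R,7S,8S)-allylic alcohol
Product: 21 (1S,3R,6R,7S,8S)-C1 acetate with the aryl TIPS ether
Conditions: PPh3, DIAD, AcOH, toluene, 0 °C → rt
Reagents that add atoms: acetic acid, CC(=O)O
Why: The Mitsunobu reaction with acetic acid installs the acetate with inversion at C1 (SN2 from the open face anti to the angular methyl), giving (1S); the tertiary hydroxyl does not react and the phenol is masked.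

**Step 15**
Reactants: 21 (1S,3R,6R,7S,8S)-C1 acetate with the aryl TIPS ether
Product: 22 target CNP0305796.2
Conditions: TBAF, AcOH (1:1), THF, 0 °C
Reagents that add atoms: none
Why: Buffered fluoride cleaves the electron-poor aryl silyl ether quickly, while the alkyl acetate, the benzoate and the tertiary alcohol are not affected (silyl ether deprotection).

**Compound list**
1 | (R)-4-(tert-butyldimethylsilyloxy)cyclopent-2-en-1-one | O=C1C[C@@H](O[Si](C)(C)C(C)(C)C)C=C1 | starting material
2 | (R)-4-(tert-butyldimethylsilyloxy)-2-iodocyclopent-2-en-1-one | O=C1C[C@@H](O[Si](C)(C)C(C)(C)C)C=C1I | intermediate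
3 | (R)-4-(tert-butyldimethylsilyloxy)-2-methylcyclopent-2-en-1-one | O=C1C[C@@H](O[Si](C)(C)C(C)(C)C)C=C1C | intermediate
4 | 4-methylpent-4-enal | CC(=C)CCC=O | starting material
5 | lithium cross-conjugated enolate of 3 (not isolated) | [Li]OC1=C[C@@H](O[Si](C)(C)C(C)(C)C)C=C1C | intermediate
6 | aldol adduct, side chain trans to the silyloxy group, carbinol epimers | O=C1[C@H](C(O)CCC(C)=C)[C@@H](O[Si](C)(C)C(C)(C)C)C=C1C | intermediate
7 | saturated hydroxy ketone, 2,3-trans, methyl drawn cis to the silyloxy group | O=C1[C@H](C(O)CCC(C)=C)[C@@H](O[Si](C)(C)C(C)(C)C)C[C@H]1C | intermediate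
8 | β-diketone, drawn as the ring enol | OC1=C(C(=O)CCC(C)=C)[C@@H](O[Si](C)(C)C(C)(C)C)C[C@H]1C | intermediate
9 | enol acetate (photosubstrate), (3S), methyl drawn cis to the silyloxy group | CC(=O)OC1=C(C(=O)CCC(C)=C)[C@@H](O[Si](C)(C)C(C)(C)C)C[C@H]1C | intermediate
10 | tricyclic cyclobutyl acetate photoadduct (not isolated) | CC(=O)O[C@@]12C[C@@]3(C)CCC(=O)[C@@]13[C@@H](O[Si](C)(C)C(C)(C)C)C[C@H]2C | intermediate
11 | tricyclic cyclobutanol (not isolated) | O[C@@]12C[C@@]3(C)CCC(=O)[C@@]13[C@@H](O[Si](C)(C)C(C)(C)C)C[C@H]2C | intermediate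
12 | trans-fused hydroazulene-1,6-dione, C8 silyl ether, (3R,7S,8S) | O=C1C[C@@]2(C)CCC(=O)[C@@H]2[C@@H](O[Si](C)(C)C(C)(C)C)C[C@H]1C | intermediate
13 | 8-hydroxy-1,6-dione, (3R,7S,8S) | O=C1C[C@@]2(C)CCC(=O)[C@@H]2[C@@H](O)C[C@H]1C | intermediate
14 | keto diol with the C6 isopropyl carbinol, (3R,6R,7S,8S) | O=C1C[C@@]2(C)CC[C@@](O)(C(C)C)[C@@H]2[C@@H](O)C[C@H]1C | intermediate
15 | 4-hydroxybenzoic acid | OC(=O)c1ccc(O)cc1 | starting material
16 | triisopropylsilyl 4-(triisopropylsilyloxy)benzoate (not isolated) | CC(C)[Si](OC(=O)c1ccc(O[Si](C(C)C)(C(C)C)C(C)C)cc1)(C(C)C)C(C)C | intermediate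
17 | 4-(triisopropylsilyloxy)benzoic acid | OC(=O)c1ccc(O[Si](C(C)C)(C(C)C)C(C)C)cc1 | intermediate
18 | C8 aroate, C1 ketone, C6 carbinol | O=C1C[C@@]2(C)CC[C@@](O)(C(C)C)[C@@H]2[C@@H](OC(=O)c2ccc(O[Si](C(C)C)(C(C)C)C(C)C)cc2)C[C@H]1C | intermediate
19 | C9=C10 enone | O=C1C[C@@]2(C)CC[C@@](O)(C(C)C)[C@@H]2[C@@H](OC(=O)c2ccc(O[Si](C(C)C)(C(C)C)C(C)C)cc2)C=C1C | intermediate
20 | (1R)-allylic alcohol | O[C@@H]1C[C@@]2(C)CC[C@@](O)(C(C)C)[C@@H]2[C@@H](OC(=O)c2ccc(O[Si](C(C)C)(C(C)C)C(C)C)cc2)C=C1C | intermediate
21 | (1S)-acetate, aryl TIPS ether | CC(=O)O[C@H]1C[C@@]2(C)CC[C@@](O)(C(C)C)[C@@H]2[C@@H](OC(=O)c2ccc(O[Si](C(C)C)(C(C)C)C(C)C)cc2)C=C1C | intermediate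
22 | CNP0305796.2, (1S,3R,6R,7S,8S) in skeleton numbering | CC(=O)O[C@H]1C[C@@]2(C)CC[C@@](O)(C(C)C)[C@@H]2[C@@H](OC(=O)c2ccc(O)cc2)C=C1C | target

**Step count**
Total steps: 15. Longest linear sequence: 14 (steps 1–9 and 11–15).

**Steps most likely to fail**

Step 7. The carbonate-promoted fragmentation passes through the C6/C7 enolate, which may expel the C8 silyloxy group (E1cB) or be protonated to the cis-fused epimer without reaching equilibrium; lower facial selectivity in the cycloaddition would show up as the C3 epimer. The fallback sets out from 8 and unveils the cyclobutanol without base. Benzyl chloroformate and pyridine give the enol benzyl carbonate F1. Irradiation as in step 7 gives the cyclobutyl benzyl carbonate F2. Hydrogenolysis (H2, Pd/C, EtOAc) then releases the cyclobutanol 11, which opens to the dione and ketonises through the neutral enol. The route is rejoined at 12.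

Step 9. The reagent may attack the C1 carbonyl as well, transfer a β-hydride instead of adding, or enolise C7 with retro-aldol opening of the β-hydroxy ketone. The fallback sets out from 13 and removes C1 from the competition:
- 4-(Triisopropylsilyloxy)benzaldehyde F3 (from 4-hydroxybenzaldehyde, TIPSCl and imidazole) and catalytic SmI2 in THF at −10 °C effect an Evans–Tishchenko reduction. It acts only on the β-hydroxy ketone and gives the C8 aroate with a secondary C6 alcohol F4.
- Ethylene glycol and PPTS convert the remaining C1 ketone into the dioxolane F5.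
- Dess–Martin oxidation gives the C6 ketone F6.
- iPrMgCl/CeCl3 at −78 °C adds from the H7 face to give the tertiary carbinol F7.
- PPTS in wet acetone removes the dioxolane and returns to the route at 18; steps 9 and 11 are replaced.

Step 14. Displacement at the hindered allylic C1 may be diverted to SN2′ attack at C9 or to elimination to a diene, and the step relies on step 13 having delivered hydride from the predicted face. The fallback sets out from 19 and sets C1 under reagent control. Corey–Bakshi–Shibata reduction with (R)-2-methyl-CBS-oxazaborolidine and catecholborane in toluene at −78 °C gives the (1S)-allylic alcohol F8. Ac2O, DMAP and pyridine acetylate it with retention. The route is rejoined at 21; steps 13 and 14 are replaced.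

**Further compounds**
F1 | step 7 | enol benzyl carbonate of 8 | O=C(OCc1ccccc1)OC1=C(C(=O)CCC(C)=C)[C@@H](O[Si](C)(C)C(C)(C)C)C[C@H]1C
F2 | step 7 | tricyclic cyclobutyl benzyl carbonate photoadduct | O=C(OCc1ccccc1)O[C@@]12C[C@@]3(C)CCC(=O)[C@@]13[C@@H](O[Si](C)(C)C(C)(C)C)C[C@H]2C
F3 | step 9 | 4-(triisopropylsilyloxy)benzaldehyde | O=Cc1ccc(O[Si](C(C)C)(C(C)C)C(C)C)cc1
F4 | step 9 | C8 aroate with secondary C6 alcohol and C1 ketone | O=C1C[C@@]2(C)CC[C@H](O)[C@@H]2[C@@H](OC(=O)c2ccc(O[Si](C(C)C)(C(C)C)C(C)C)cc2)C[C@H]1C
F5 | step 9 | C1 dioxolane of F4 | C12(OCCO1)C[C@@]3(C)CC[C@H](O)[C@@H]3[C@@H](OC(=O)c3ccc(O[Si](C(C)C)(C(C)C)C(C)C)cc3)C[C@H]2C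
F6 | step 9 | C1 dioxolane with C6 ketone | C12(OCCO1)C[C@@]3(C)CCC(=O)[C@@H]3[C@@H](OC(=O)c3ccc(O[Si](C(C)C)(C(C)C)C(C)C)cc3)C[C@H]2C
F7 | step 9 | C1 dioxolane with C6 isopropyl carbinol | C12(OCCO1)C[C@@]3(C)CC[C@@](O)(C(C)C)[C@@H]3[C@@H](OC(=O)c3ccc(O[Si](C(C)C)(C(C)C)C(C)C)cc3)C[C@H]2C
F8 | step 14 | (1S)-allylic alcohol | O[C@H]1C[C@@]2(C)CC[C@@](O)(C(C)C)[C@@H]2[C@@H](OC(=O)c2ccc(O[Si](C(C)C)(C(C)C)C(C)C)cc2)C=C1C
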